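**Retrosynthetic overview** (azulene locants of the target: C-1 = C(CH2OH)(side chain), C-2 = CH(CH3), C-3 = CH2, C-3a = C(CHO), C-4 = CH(OH), C-8a = ring-fusion CH)
1. End game: acid unmasks the C-3a aldehyde (dimethyl acetal) and the C-4 alcohol (silyl ether); the (Z)-butenediol comes from a 3-substituted furan (singlet oxygen, then borohydride) and the C-1 CH2OH from a nitrile.
2. C-1 is made quaternary by convex-face alkylation of a bicyclic nitrile with 3-(2-iodoethyl)furan; the C-2 methyl comes from convex-face hydrogenation of an exocyclic methylene.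
3. Key disconnection: the whole bicycle from an acyclic N-acyloxyphthalimide in one reductive radical cascade that forms the C-3a–C-8a ring-fusion bond (7-exo, seven-membered ring first) and then the C-1–C-2 bond (5-exo-dig, five-membered ring second).
4. Enabling feature: the cyclopentane is a three-carbon unit (C-3a, C-3, C-2) laid across a two-carbon unit (C-8a, C-1) whose C-8a also belongs to the cycloheptene. C-3a bears only carbon substituents (masked CHO, the C-4 carbinol, C-3), so it can be a tertiary radical born from a carboxylic acid; C-8a is β to the carbon that carries the future CH2OH, so C-8a=C-1 can be an acrylonitrile; C-2 with its methyl can be a terminal alkyne.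
5. The acyclic precursor comes from an asymmetric Nozaki–Hiyama–Kishi coupling of a malonate-derived aldehyde with a (Z)-vinyl iodide; the C-4 carbinol set there is the only stereocentre made by a chiral reagent and controls C-3a and C-8a in the key step and, through the bicycle, C-2 and C-1.

Key step: step 9

Remark: 2-(furan-3-yl)ethan-1-ol is taken as a catalogue compound, and the nitrile double bond made in step 4 is drawn as its expected major Z isomer, the E isomer being equally usable because this double bond is consumed in step 9.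

**Route**

Step 1
Reactants: 1 dimethyl 2-(prop-2-yn-1-yl)propanedioate; 2 trimethyl orthoformate
Product: 3 dimethyl 2-(dimethoxymethyl)-2-(prop-2-yn-1-yl)propanedioate
Conditions: TiCl4, Et3N, CH2Cl2, −78 °C; then 2, −78 → 0 °C
Reagents that add atoms: none
Why: Soft enolisation gives the titanium enolate of the malonate, which should be C-alkylated by the dimethoxycarbenium ion released from the orthoformate (enolate–orthoester alkylation); no stereocentre is formed.

Step 2
Reactants: 3 dimethyl 2-(dimethoxymethyl)-2-(prop-2-yn-1-yl)propanedioate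
Product: 4 methyl 2-(dimethoxymethyl)-2-formylpent-4-ynoate (racemic)
Conditions: i-Bu2AlH (1.05 equiv), CH2Cl2, −78 °C; aqueous potassium sodium tartrate
Reagents that add atoms: none
Why: Partial ester reduction: one of the two enantiotopic esters should stop at the aldehyde level because the chelated aluminium hemiacetal survives at −78 °C until work-up, and the racemic quaternary centre is harmless because it becomes a radical in step 9.

Step 3
Reactants: 5 pent-4-enal; 6 ethyltriphenylphosphonium iodide
Product: 8 (5Z)-6-iodohepta-1,5-diene, via iodophosphonium salt 7 (not isolated)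
Conditions: 6, n-BuLi, THF, 0 °C; I2, −78 °C; NaN(SiMe3)2, −20 °C; 5, −78 °C → rt
Reagents that add atoms: iodine, [I][I]
Why: Wittig iodo-olefination (Stork–Zhao type): the α-iodo ylide made by iodination and deprotonation of the ethylidene ylide should give the trisubstituted vinyl iodide with iodine cis to the chain under kinetic control.

Step 4
Reactants: 8 (5Z)-6-iodohepta-1,5-diene; 9 acrylonitrile
Product: 10 (2Z,6Z)-7-iodoocta-2,6-dienenitrile
Conditions: second-generation Hoveyda–Grubbs catalyst RuCl2(H2IMes)(=CH-C6H4-2-O-i-Pr) (5 mol %), 9 (excess), CH2Cl2, 40 °C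
Reagents that add atoms: none
Why: Olefin cross-metathesis of the terminal alkene with acrylonitrile, in which the trisubstituted iodoalkene is too hindered to take part and the geometry of the new double bond is of no consequence.

Step 5
Reactants: 4 methyl 2-(dimethoxymethyl)-2-formylpent-4-ynoate; 10 (2Z,6Z)-7-iodoocta-2,6-dienenitrile
Product: 11 methyl 2-[(1R,2Z,6Z)-7-cyano-1-hydroxy-2-methylhepta-2,6-dien-1-yl]-2-(dimethoxymethyl)pent-4-ynoate (both epimers at the quaternary carbon)
Conditions: CrCl2 (3 equiv), (R)-N-[2-(4-tert-butyl-4,5-dihydro-1,3-oxazol-2-yl)-6-methylphenyl]methanesulfonamide (3.3 equiv), Et3N, NiCl2 (10 mol %), THF, rt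
Reagents that add atoms: none
Why: Asymmetric Nozaki–Hiyama–Kishi coupling: the alkenylchromium species formed from 10 with retention of geometry should add only to the aldehyde, and the sulfonamide-bound chromium should set the (R)-carbinol by reagent control (the sense to be confirmed on a model aldehyde, the antipodal ligand being used otherwise), because the racemic quaternary neighbour offers three substituents of similar size.

Step 6
Reactants: 11 methyl 2-[(1R,2Z,6Z)-7-cyano-1-hydroxy-2-methylhepta-2,6-dien-1-yl]-2-(dimethoxymethyl)pent-4-ynoate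
Product: 12 methyl 2-[(1R,2Z,6Z)-7-cyano-2-methyl-1-(triethylsilyloxy)hepta-2,6-dien-1-yl]-2-(dimethoxymethyl)pent-4-ynoate
Conditions: Et3SiOTf, 2,6-lutidine, CH2Cl2, −78 → 0 °C
Reagents that add atoms: triethylsilyl trifluoromethanesulfonate, CC[Si](CC)(CC)OS(=O)(=O)C(F)(F)F
Why: Silyl ether formation on the hindered allylic alcohol with a silyl triflate and a hindered pyridine base; no stereocentre changes.

Step 7
Reactants: 12 methyl 2-[(1R,2Z,6Z)-7-cyano-2-methyl-1-(triethylsilyloxy)hepta-2,6-dien-1-yl]-2-(dimethoxymethyl)pent-4-ynoate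
Product: 13 2-[(1R,2Z,6Z)-7-cyano-2-methyl-1-(triethylsilyloxy)hepta-2,6-dien-1-yl]-2-(dimethoxymethyl)pent-4-ynoic acid
Conditions: LiI, pyridine, 110 °C; cold 0.5 M HCl
Reagents that add atoms: none
Why: Nucleophilic demethylation (SN2 attack of iodide on the O-methyl group) should free the acid without attack at the hindered acyl carbon and without touching the silyl ether, acetal or nitrile.

Step 8
Reactants: 13 2-[(1R,2Z,6Z)-7-cyano-2-methyl-1-(triethylsilyloxy)hepta-2,6-dien-1-yl]-2-(dimethoxymethyl)pent-4-ynoic acid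
Product: 14 1,3-dioxoisoindolin-2-yl 2-[(1R,2Z,6Z)-7-cyano-2-methyl-1-(triethylsilyloxy)hepta-2,6-dien-1-yl]-2-(dimethoxymethyl)pent-4-ynoate
Conditions: N-hydroxyphthalimide, N,N'-diisopropylcarbodiimide, 4-(dimethylamino)pyridine (cat.), CH2Cl2, rt
Reagents that add atoms: N-hydroxyphthalimide, O=C1c2ccccc2C(=O)N1O
Why: Carbodiimide (Steglich-type) esterification gives the redox-active ester needed for reductive decarboxylation.

Step 9
Reactants: 14 1,3-dioxoisoindolin-2-yl 2-[(1R,2Z,6Z)-7-cyano-2-methyl-1-(triethylsilyloxy)hepta-2,6-dien-1-yl]-2-(dimethoxymethyl)pent-4-ynoate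
Product: 17 (3aR,4R,8aR)-3a-(dimethoxymethyl)-5-methyl-2-methylidene-4-(triethylsilyloxy)-1,2,3,3a,4,7,8,8a-octahydroazulene-1-carbonitrile (C-1 epimers), via tertiary radical 15 (not isolated), via cyano-stabilised radical 16 (not isolated)
Conditions: Ru(bpy)3(PF6)2 (2 mol %), Hantzsch ester (1.5 equiv, slow addition), i-Pr2NEt, CH2Cl2 (0.005 M), blue LEDs, 25 °C
Reagents that add atoms: none
Why: Electron transfer from the photoreduced ruthenium complex to the N-acyloxyphthalimide releases CO2, phthalimide anion and the tertiary radical 15, which closes the cycloheptene by 7-exo-trig conjugate addition to the acrylonitrile terminus (Giese type) to give the α-cyano radical 16; 16 closes the cyclopentane by 5-exo-dig attack on the propargyl alkyne and the vinyl radical is quenched by the Hantzsch ester. The closest known reactions are the reductive decarboxylative Giese additions of tertiary N-acyloxyphthalimides to electron-poor alkenes and radical addition–5-exo-dig cyclisation cascades. C-3a and C-8a are set from the C-4 silyloxy centre through a chair-like cycloheptene transition state in which OSiEt3, the dimethoxymethyl group and the cyanovinyl terminus are all pseudo-equatorial and only the slender propargyl group is pseudo-axial (the C-4 hydrogen eclipses the bulky dimethoxymethyl group, as allylic 1,3-strain demands), so the new bond forms anti to OSiEt3 and the C-8a hydrogen ends cis to the dimethoxymethyl group. The pseudo-axial propargyl group and the pseudo-equatorial radical arm are then cis on adjacent carbons and can close only to the cis-fused bicycle, while C-1 forms as an epimer mixture that is planarised again in step 12. Both epimers of 14 at the carboxyl-bearing carbon converge on the same radical 15. The step needs ring closure to outrun hydrogen transfer and a 1,5-hydrogen shift from the allylic CH2 (secured by high dilution, slow addition of the hydrogen donor and polarity matching: nucleophilic tertiary radical onto the acceptor alkene, electrophilic α-cyano radical onto the alkyne), 7-exo over 8-endo attack (only attack at the β-carbon gives the nitrile-stabilised radical) and 5-exo-dig closure over transannular attack on the ring alkene (the radical arm is pseudo-equatorial and cannot reach it).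

Step 10
Reactants: 17 (3aR,4R,8aR)-3a-(dimethoxymethyl)-5-methyl-2-methylidene-4-(triethylsilyloxy)-1,2,3,3a,4,7,8,8a-octahydroazulene-1-carbonitrile
Product: 18 (2R,3aR,4R,8aR)-3a-(dimethoxymethyl)-2,5-dimethyl-4-(triethylsilyloxy)-1,2,3,3a,4,7,8,8a-octahydroazulene-1-carbonitrile (C-1 epimers)
Conditions: H2 (1 atm), RhCl(PPh3)3 (10 mol %), benzene, rt
Reagents that add atoms: none
Why: Homogeneous hydrogenation should reduce only the 1,1-disubstituted exocyclic alkene and deliver hydrogen to the convex face of the cis-fused bicycle, syn to the C-8a hydrogen, because the concave face is covered by C-4 and C-8 of the seven-membered ring, so the new methyl group ends on the concave face (2R).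

Step 11
Reactants: 19 2-(furan-3-yl)ethan-1-ol
Product: 20 3-(2-iodoethyl)furan
Conditions: I2, PPh3, imidazole, CH2Cl2, 0 °C → rt
Reagents that add atoms: iodine, [I][I]
Why: Appel-type iodination of the primary alcohol under neutral conditions that the furan tolerates.

Step 12
Reactants: 18 (2R,3aR,4R,8aR)-3a-(dimethoxymethyl)-2,5-dimethyl-4-(triethylsilyloxy)-1,2,3,3a,4,7,8,8a-octahydroazulene-1-carbonitrile; 20 3-(2-iodoethyl)furan
Product: 21 (1R,2R,3aR,4R,8aR)-3a-(dimethoxymethyl)-1-[2-(furan-3-yl)ethyl]-2,5-dimethyl-4-(triethylsilyloxy)-1,2,3,3a,4,7,8,8a-octahydroazulene-1-carbonitrile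
Conditions: LiN(i-Pr)2, THF, −78 °C; DMPU, 20, −78 → 0 °C
Reagents that add atoms: none
Why: Alkylation of the lithiated nitrile, a planar and sterically undemanding nucleophile suited to quaternary centres, in which the iodide should enter from the convex face, anti to the C-2 methyl group and to C-8, which sets C-1 with the side chain cis to the C-8a hydrogen.

Step 13
Reactants: 21 (1R,2R,3aR,4R,8aR)-3a-(dimethoxymethyl)-1-[2-(furan-3-yl)ethyl]-2,5-dimethyl-4-(triethylsilyloxy)-1,2,3,3a,4,7,8,8a-octahydroazulene-1-carbonitrile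
Product: 22 (1R,2R,3aR,4R,8aR)-3a-(dimethoxymethyl)-1-[2-(furan-3-yl)ethyl]-2,5-dimethyl-4-(triethylsilyloxy)-1,2,3,3a,4,7,8,8a-octahydroazulene-1-carbaldehyde
Conditions: i-Bu2AlH, toluene, −78 → 0 °C; aqueous potassium sodium tartrate, then moist SiO2
Reagents that add atoms: water, O
Why: Nitrile-to-aldehyde reduction: the hydride adds once to give the N-aluminated aldimine, which is hydrolysed on work-up to the non-enolisable aldehyde without change at any stereocentre.

Step 14
Reactants: 22 (1R,2R,3aR,4R,8aR)-3a-(dimethoxymethyl)-1-[2-(furan-3-yl)ethyl]-2,5-dimethyl-4-(triethylsilyloxy)-1,2,3,3a,4,7,8,8a-octahydroazulene-1-carbaldehyde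
Product: 25 (2Z)-2-{2-[(1R,2R,3aR,4R,8aR)-3a-(dimethoxymethyl)-1-(hydroxymethyl)-2,5-dimethyl-4-(triethylsilyloxy)-1,2,3,3a,4,7,8,8a-octahydroazulen-1-yl]ethyl}but-2-ene-1,4-diol, via furan endoperoxide 23 (not isolated), via trialdehyde 24 (not isolated)
Conditions: O2, rose bengal, visible light, CH2Cl2–MeOH, −78 °C; Me2S; NaBH4, CeCl3·7H2O, −78 → 0 °C
Reagents that add atoms: dioxygen, O=O
Why: Furan photooxygenation: singlet oxygen should add [4+2] to the furan much faster than it undergoes the ene reaction with the trisubstituted ring alkene, Me2S reduces the endoperoxide to the (Z)-enedial, and Luche reduction converts all three aldehydes to alcohols, the Z geometry being inherited from the furan ring.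

Step 15
Reactants: 25 (2Z)-2-{2-[(1R,2R,3aR,4R,8aR)-3a-(dimethoxymethyl)-1-(hydroxymethyl)-2,5-dimethyl-4-(triethylsilyloxy)-1,2,3,3a,4,7,8,8a-octahydroazulen-1-yl]ethyl}but-2-ene-1,4-diol
Product: 26 (1R,2R,3aR,4R,8aR)-4-hydroxy-1-[(3Z)-5-hydroxy-3-(hydroxymethyl)pent-3-en-1-yl]-1-(hydroxymethyl)-2,5-dimethyl-1,2,3,3a,4,7,8,8a-octahydroazulene-3a-carbaldehyde (target)
Conditions: 1 M HCl, THF, 0 °C → rt
Reagents that add atoms: water, O
Why: Acetal hydrolysis and desilylation in one acidic operation should give the free aldehyde, which stays open because no hydroxyl can reach it through a five- or six-membered hemiacetal.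

**Compound list**
1 | dimethyl 2-(prop-2-yn-1-yl)propanedioate | COC(=O)C(CC#C)C(=O)OC | starting material
2 | trimethyl orthoformate | COC(OC)OC | starting material
3 | dimethyl 2-(dimethoxymethyl)-2-(prop-2-yn-1-yl)propanedioate | COC(=O)C(CC#C)(C(OC)OC)C(=O)OC | intermediate
4 | methyl 2-(dimethoxymethyl)-2-formylpent-4-ynoate (racemic) | COC(=O)C(CC#C)(C=O)C(OC)OC | intermediate
5 | pent-4-enal | C=CCCC=O | starting material
6 | ethyltriphenylphosphonium iodide | CC[P+](c1ccccc1)(c1ccccc1)c1ccccc1.[I-] | starting material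
7 | (1-iodoethyl)triphenylphosphonium iodide (not isolated) | CC(I)[P+](c1ccccc1)(c1ccccc1)c1ccccc1.[I-] | intermediate
8 | (5Z)-6-iodohepta-1,5-diene | C=CCC/C=C(/C)\I | intermediate
9 | acrylonitrile | C=CC#N | starting material
10 | (2Z,6Z)-7-iodoocta-2,6-dienenitrile | N#C/C=C\CC/C=C(/C)\I | intermediate
11 | methyl 2-[(1R,2Z,6Z)-7-cyano-1-hydroxy-2-methylhepta-2,6-dien-1-yl]-2-(dimethoxymethyl)pent-4-ynoate (both epimers at the quaternary carbon) | COC(=O)C(CC#C)(C(OC)OC)[C@@H](/C(C)=C\CC/C=C\C#N)O | intermediate
12 | methyl 2-[(1R,2Z,6Z)-7-cyano-2-methyl-1-(triethylsilyloxy)hepta-2,6-dien-1-yl]-2-(dimethoxymethyl)pent-4-ynoate | COC(=O)C(CC#C)(C(OC)OC)[C@@H](/C(C)=C\CC/C=C\C#N)O[Si](CC)(CC)CC | intermediate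
13 | 2-[(1R,2Z,6Z)-7-cyano-2-methyl-1-(triethylsilyloxy)hepta-2,6-dien-1-yl]-2-(dimethoxymethyl)pent-4-ynoic acid | OC(=O)C(CC#C)(C(OC)OC)[C@@H](/C(C)=C\CC/C=C\C#N)O[Si](CC)(CC)CC | intermediate
14 | 1,3-dioxoisoindolin-2-yl 2-[(1R,2Z,6Z)-7-cyano-2-methyl-1-(triethylsilyloxy)hepta-2,6-dien-1-yl]-2-(dimethoxymethyl)pent-4-ynoate | O=C(ON1C(=O)c2ccccc2C1=O)C(CC#C)(C(OC)OC)[C@@H](/C(C)=C\CC/C=C\C#N)O[Si](CC)(CC)CC | intermediate
15 | tertiary radical formed from 14 by loss of CO2 and phthalimide anion (not isolated) | [C](CC#C)(C(OC)OC)[C@@H](/C(C)=C\CC/C=C\C#N)O[Si](CC)(CC)CC | intermediate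
16 | monocyclic α-cyano radical, cycloheptene closed (not isolated) | CC1=CCC[C@H]([CH]C#N)[C@](C(OC)OC)(CC#C)[C@@H]1O[Si](CC)(CC)CC | intermediate
17 | (3aR,4R,8aR)-3a-(dimethoxymethyl)-5-methyl-2-methylidene-4-(triethylsilyloxy)-1,2,3,3a,4,7,8,8a-octahydroazulene-1-carbonitrile (C-1 epimers) | CC1=CCC[C@H]2[C@](C(OC)OC)(CC(=C)C2C#N)[C@@H]1O[Si](CC)(CC)CC | intermediate
18 | (2R,3aR,4R,8aR)-3a-(dimethoxymethyl)-2,5-dimethyl-4-(triethylsilyloxy)-1,2,3,3a,4,7,8,8a-octahydroazulene-1-carbonitrile (C-1 epimers) | CC1=CCC[C@H]2[C@](C(OC)OC)(C[C@@H](C)C2C#N)[C@@H]1O[Si](CC)(CC)CC | intermediate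
19 | 2-(furan-3-yl)ethan-1-ol | OCCc1ccoc1 | starting material
20 | 3-(2-iodoethyl)furan | ICCc1ccoc1 | intermediate
21 | (1R,2R,3aR,4R,8aR)-3a-(dimethoxymethyl)-1-[2-(furan-3-yl)ethyl]-2,5-dimethyl-4-(triethylsilyloxy)-1,2,3,3a,4,7,8,8a-octahydroazulene-1-carbonitrile | CC1=CCC[C@H]2[C@](C(OC)OC)(C[C@@H](C)[C@]2(C#N)CCc3ccoc3)[C@@H]1O[Si](CC)(CC)CC | intermediate
22 | (1R,2R,3aR,4R,8aR)-3a-(dimethoxymethyl)-1-[2-(furan-3-yl)ethyl]-2,5-dimethyl-4-(triethylsilyloxy)-1,2,3,3a,4,7,8,8a-octahydroazulene-1-carbaldehyde | CC1=CCC[C@H]2[C@](C(OC)OC)(C[C@@H](C)[C@]2(C=O)CCc3ccoc3)[C@@H]1O[Si](CC)(CC)CC | intermediate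
23 | furan endoperoxide of 22, 2,3,7-trioxabicyclo[2.2.1]hept-5-en-5-yl in place of furan-3-yl (not isolated) | CC1=CCC[C@H]2[C@](C(OC)OC)(C[C@@H](C)[C@]2(C=O)CCC3=CC4OOC3O4)[C@@H]1O[Si](CC)(CC)CC | intermediate
24 | trialdehyde: (2Z)-2-substituted but-2-enedial carrying the C-1 formyl bicycle (not isolated) | CC1=CCC[C@H]2[C@](C(OC)OC)(C[C@@H](C)[C@]2(C=O)CC/C(=C/C=O)C=O)[C@@H]1O[Si](CC)(CC)CC | intermediate
25 | (2Z)-2-{2-[(1R,2R,3aR,4R,8aR)-3a-(dimethoxymethyl)-1-(hydroxymethyl)-2,5-dimethyl-4-(triethylsilyloxy)-1,2,3,3a,4,7,8,8a-octahydroazulen-1-yl]ethyl}but-2-ene-1,4-diol | CC1=CCC[C@H]2[C@](C(OC)OC)(C[C@@H](C)[C@]2(CO)CC/C(=C/CO)CO)[C@@H]1O[Si](CC)(CC)CC | intermediate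
26 | (1R,2R,3aR,4R,8aR)-4-hydroxy-1-[(3Z)-5-hydroxy-3-(hydroxymethyl)pent-3-en-1-yl]-1-(hydroxymethyl)-2,5-dimethyl-1,2,3,3a,4,7,8,8a-octahydroazulene-3a-carbaldehyde | CC1=CCC[C@H]2[C@](C=O)(C[C@@H](C)[C@]2(CO)CC/C(=C/CO)CO)[C@@H]1O | target

**Step count and risks**

Total number of steps: 15. Longest linear sequence: 12 steps (1, 2, 5, 6, 7, 8, 9, 10, 12, 13, 14, 15).

Risk 1 (step 9, the key step): the cascade may stop early. Hydrogen transfer to the nitrile-stabilised radical, or a 1,5-hydrogen shift to the tertiary radical, can be faster than ring closure, so that only the seven-membered ring, or no ring, is formed. The fallback runs the two ring closures as separate radical chain reactions and sets out from acid 13. Esterification with N-hydroxypyridine-2-thione (N,N'-diisopropylcarbodiimide, dark) gives the Barton ester F1. Irradiation with visible light at high dilution without a hydrogen donor lets the tertiary radical close the seven-membered ring, and the α-cyano radical is capped by pyridylthio group transfer from a second molecule of the ester to give the monocyclic pyridin-2-yl sulfide F2. Slow addition of Bu3SnH and azobisisobutyronitrile in benzene at 80 °C then regenerates the α-cyano radical at very low hydrogen-donor concentration for the 5-exo-dig closure, which comes back to the route at 17.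

Risk 2 (step 5): reagent control may be incomplete. The chiral chromium complex may fail to overrule the racemic quaternary neighbour, or the terminal alkyne may engage the nickel co-catalyst, so that the carbinol forms with low enantiomeric purity or in low conversion. The fallback sets out from 4 and 10. An achiral chromium-mediated coupling (CrCl2, NiCl2 cat., DMF) gives the alcohol as a stereoisomer mixture F3, and Dess–Martin periodinane oxidises it to the enone F4. Corey–Bakshi–Shibata reduction ((S)-2-methyl-CBS-oxazaborolidine, catecholborane, toluene, −78 °C), with the fully substituted carbon as the large group, then sets the (R)-carbinol and comes back to the route at 11.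

Risk 3 (step 12): the congested nitrile anion may act as a base toward the iodide (elimination to 3-vinylfuran), or C–C bond formation at the crowded centre may be too slow. The fallback alkylates one step earlier and sets out from 17, whose allylic nitrile is more acidic and whose anion is flanked by an sp2 carbon. Deprotonation with LiN(i-Pr)2 and α-alkylation with 20 from the convex face gives the 2-methylidene nitrile F5, and hydrogenation of its exocyclic alkene with RhCl(PPh3)3 comes back to the route at 21.

**Further compounds**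
F1 | step 9 | 2-thioxopyridin-1(2H)-yl 2-[(1R,2Z,6Z)-7-cyano-2-methyl-1-(triethylsilyloxy)hepta-2,6-dien-1-yl]-2-(dimethoxymethyl)pent-4-ynoate | O=C(ON1C=CC=CC1=S)C(CC#C)(C(OC)OC)[C@@H](/C(C)=C\CC/C=C\C#N)O[Si](CC)(CC)CC
F2 | step 9 | 2-[(1S,2R,3R)-2-(dimethoxymethyl)-4-methyl-2-(prop-2-yn-1-yl)-3-(triethylsilyloxy)cyclohept-4-en-1-yl]-2-(pyridin-2-ylsulfanyl)acetonitrile (epimers at the α-carbon) | CC1=CCC[C@H](C(Sc2ccccn2)C#N)[C@](C(OC)OC)(CC#C)[C@@H]1O[Si](CC)(CC)CC
F3 | step 5 | methyl 2-[(2Z,6Z)-7-cyano-1-hydroxy-2-methylhepta-2,6-dien-1-yl]-2-(dimethoxymethyl)pent-4-ynoate (stereoisomer mixture) | COC(=O)C(CC#C)(C(OC)OC)C(O)/C(C)=C\CC/C=C\C#N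
F4 | step 5 | methyl 2-[(2Z,6Z)-7-cyano-2-methylhepta-2,6-dienoyl]-2-(dimethoxymethyl)pent-4-ynoate (racemic) | COC(=O)C(CC#C)(C(OC)OC)C(=O)/C(C)=C\CC/C=C\C#N
F5 | step 12 | (1S,3aR,4R,8aR)-3a-(dimethoxymethyl)-1-[2-(furan-3-yl)ethyl]-5-methyl-2-methylidene-4-(triethylsilyloxy)-1,2,3,3a,4,7,8,8a-octahydroazulene-1-carbonitrile | CC1=CCC[C@H]2[C@](C(OC)OC)(CC(=C)[C@]2(C#N)CCc3ccoc3)[C@@H]1O[Si](CC)(CC)CC
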